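The earlier runs and the new flask are simulated with made-up constants.

Start with the easy count. A saturated solution holds 110 mM of reagent against 2.0 M of substrate in this flask, so the bench rule, which counts one solutionful of reagent, lets 5.50% of the charge react.

| flask | substrate | gas | remark | time |
|---|---|---|---|---|
| alder | 1 M | 110 mM (held) | run made earlier |  |
| ash | 1.5 M | 110 mM (held) | run made earlier |  |
| flask | 2.0 M | 110 mM (held) |  | 4.0 min |

- alder (time / min: product / %, substrate / %): 0.200: 7.5, 33.1; 0.667: 37.9, 0.6; 1.00: 47.3, 1.0; 2.00: 54.0, 0; 2.50: 55.0, 0.3; 3.00: 54.0, 0
- ash (time / min: product / %, substrate / %): 0.200: 8.0, 39.7; 0.667: 38.7, 2.1; 1.00: 48.8, 0.8; 2.00: 55.7, 0.4; 2.50: 55.6, 1.3; 3.00: 55.6, 0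

(standard deviation of a reading: 0.5 percentage points)

- at the start none of reagent is dissolved
- the numbers in the tables scatter with a standard deviation of 0.5 percentage points
- steps that have been proposed: substrate + reagent -> intermediate A; gas <-> reagent; reagent + intermediate A -> intermediate B; intermediate D <-> intermediate E; intermediate B <-> intermediate C; intermediate A -> product; intermediate C -> intermediate D

* how much product there is at 4.0 min, in percent of the substrate charged
* concentration of reagent in solution at 4.0 min, in percent of saturation

Test the rule on the alder run. Its ratio allows 11.0%, yet substrate already reads 33.1% at 0.200 min. So 6.08 saturated solutions' worth has reacted, more than the solution held. The rule stops where that ratio passes one, and the proposed step from the held gas to reagent is the source the rule does not count.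

Write the reagent balance instead. Each substrate takes one reagent, and each intermediate A that misses product takes a second. No proposed step after intermediate B takes any. For a flask with no substrate or intermediate A left, that gives:

refill count = (substrate charged / saturation) × (2 − product share)

For this flask, the charge ratio is 18.2. Borrow the ash run's last product reading, 55.6%, and my count comes to 26.3. Call this the refill count, the reagent consumed, in saturated solutions' worth.

The forecast gives 56.5% of product and reagent at 99.5% of saturation at 4.0 min, reasoning: “No later step consumes reagent, so it should have recovered to saturation”.

The forecast stands on both counts: this flask gives 57.2% of product and reagent at >99.9% of saturation.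

substrate + reagent → intermediate A (k = 1.30 /M/s); gas ⇌ reagent, rate k2*(csat - [reagent]) (kL = 1.70 /s); reagent + intermediate A → intermediate B (k = 0.200 /M/s); intermediate D ⇌ intermediate E (K = 0.900, k = 0.0340 /s); intermediate B ⇌ intermediate C (K = 1.90, k = 0.0580 /s); intermediate A → product (k = 0.0230 /s); intermediate C → intermediate D (k = 0.0410 /s) With that product share, the refill count moves from 26.3 to 26.0: the reaction has consumed that many saturated solutions' worth of reagent by 4.00 min, with substrate, the limiting reagent, at 0%. Read the same flask at 1.0 min and sum the same balance by its terms: substrate reacted plus intermediates B, C, D and E gives 24.5 saturated solutions' worth. There reagent stands at 96.0% of saturation and intermediate A at 16.1%.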